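**Retrosynthetic overview**

1. Target 17 is cut at the ester C–O bond into ferulic acid 16 and 5-methoxylariciresinol 15 (Mitsunobu); C4–H of 15 comes from C4–NO2 of 14 by radical denitration, which sets the 3,4-cis relation.
2. The oxolane of 14 is cut into formaldehyde 10 and nitrocyclopropane 9: C4–C5 (nitroaldol) and O1–C2 (oxa-1,6-addition) form together after the cyclopropane opens to a p-quinone methide nitronate.
3. Enabling feature: the free 4-OH of the 3,5-dimethoxyphenyl ring is para to C2, so the ring bond O1–C2 is the alcohol adduct of a p-quinone methide, and C5H2–O1 between C4 and C2 is one formaldehyde; a nitro group on C4 supplies the carbanion and is removed again.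
4. Cyclopropane 8 comes from enal 2 and bromonitroalkane 7 by amine-catalysed Michael-initiated ring closure, which sets C3.
5. Ring order: cyclopropane (temporary, step 5), then oxolane (step 7); both C2 epimers and both C4 epimers converge.

Key step: step 7

Remark on the chemistry: oxolane numbering throughout is O1, C2 (4-hydroxy-3,5-dimethoxyphenyl), C3 (CH2O), C4 (4-hydroxy-3-methoxybenzyl), C5 (CH2). The nitro-bearing carbon of 8, 9 and 11–14 is carried as an epimer mixture (left unassigned in the SMILES) because step 8 erases it.

**Route**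

Step 1
Reactants: 1 sinapaldehyde
Product: 2 (E)-3-[4-(tert-butyldimethylsilyloxy)-3,5-dimethoxyphenyl]prop-2-enal
Conditions: TBSCl, imidazole, DMF, rt
Reagents that add atoms: tert-butyldimethylsilyl chloride, CC(C)(C)[Si](C)(C)Cl
Why: O-silylation of a phenol; the silyl ether keeps the para oxygen from acting as an electron donor until step 7 and leaves the enal free for iminium catalysis, and no stereocenter is formed.

Step 2
Reactants: 3 (E)-2-methoxy-4-(2-nitroethenyl)phenol
Product: 4 2-methoxy-4-(2-nitroethyl)phenol
Conditions: NaBH4, SiO2, CHCl3/i-PrOH, rt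
Reagents that add atoms: none
Why: conjugate hydride reduction of a β-nitrostyrene to the primary nitroalkane, the nitro group being inert to borohydride; no stereocenter is formed.

Step 3
Reactants: 4 2-methoxy-4-(2-nitroethyl)phenol
Product: 5 tert-butyl[2-methoxy-4-(2-nitroethyl)phenoxy]dimethylsilane
Conditions: TBSCl, imidazole, DMF, rt
Reagents that add atoms: tert-butyldimethylsilyl chloride, CC(C)(C)[Si](C)(C)Cl
Why: O-silylation of the phenol protects the electron-rich ring and the acidic O–H from the base and bromine of step 4; no stereocenter is formed.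

Step 4
Reactants: 5 tert-butyl[2-methoxy-4-(2-nitroethyl)phenoxy]dimethylsilane
Product: 7 [4-(2-bromo-2-nitroethyl)-2-methoxyphenoxy](tert-butyl)dimethylsilane (racemic), via potassium nitronate 6 (not isolated)
Conditions: KOt-Bu, THF, −78 °C; then added to Br2, CH2Cl2, −78 °C
Reagents that add atoms: bromine, BrBr
Why: α-bromination of a nitroalkane through its preformed nitronate, added inversely to bromine so that over-bromination and ring bromination should be avoided; the new C–Br centre is racemic and is destroyed in step 5.

Step 5
Reactants: 2 (E)-3-[4-(tert-butyldimethylsilyloxy)-3,5-dimethoxyphenyl]prop-2-enal, 7 [4-(2-bromo-2-nitroethyl)-2-methoxyphenoxy](tert-butyl)dimethylsilane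
Product: 8 (1R,3S)-2-[[4-(tert-butyldimethylsilyloxy)-3-methoxyphenyl]methyl]-3-[4-(tert-butyldimethylsilyloxy)-3,5-dimethoxyphenyl]-2-nitrocyclopropane-1-carbaldehyde (both C2 epimers)
Conditions: (S)-α,α-diphenylprolinol trimethylsilyl ether (20 mol%), Et3N, CHCl3, 0 °C to rt
Reagents that add atoms: none
Why: organocatalytic Michael-initiated ring closure (iminium then enamine activation), known for enals with bromonitromethane and bromomalonates: the bromonitronate from 7 should add to the β-carbon of the iminium ion of 2 on the face left open by the diphenyl(silyloxy)methyl group, setting the aryl-bearing carbon as S, and the enamine then displaces bromide (3-exo-tet) with the formyl group trans to the aryl group, setting the formyl-bearing carbon (the later C3) as R.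

Step 6
Reactants: 8 the nitrocyclopropane carbaldehyde
Product: 9 [(1R,3S)-2-[[4-(tert-butyldimethylsilyloxy)-3-methoxyphenyl]methyl]-3-[4-(tert-butyldimethylsilyloxy)-3,5-dimethoxyphenyl]-2-nitrocyclopropyl]methanol (both C2 epimers)
Conditions: NaBH4, THF/MeOH, −20 °C
Reagents that add atoms: none
Why: chemoselective 1,2-reduction of the aldehyde by borohydride (nitro group, cyclopropane and aryl silyl ethers are inert), so that the hydrogen on the later C3 is no longer α to a carbonyl before the basic key step; no stereocenter changes.

Step 7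
Reactants: 9 the nitrocyclopropylmethanol, 10 formaldehyde (as paraformaldehyde)
Product: 14 [(2S,3R)-2-(4-hydroxy-3,5-dimethoxyphenyl)-4-[(4-hydroxy-3-methoxyphenyl)methyl]-4-nitrooxolan-3-yl]methanol (both C4 epimers), via bisphenol cyclopropane 11 (not isolated), via quinone methide nitronate 12 (not isolated), via hydroxymethylated quinone methide 13 (not isolated)
Conditions: TBAF (2.5 equiv), (CH2O)n (5 equiv), THF (0.02 M), 0 °C to rt; then AcOH
Reagents that add atoms: none
Why: Proposed new method: fluoride removes the aryl silyl groups to give the phenoxide of 11, whose para oxygen pushes open the cyclopropane bond between the aryl-bearing and the nitro-bearing carbon to the p-quinone methide nitronate 12; the nitronate carbon adds to formaldehyde (Henry reaction, C4–C5) and the new primary hydroxyl of 13 adds to the exocyclic quinone methide carbon (O1–C2), which restores the aromatic ring and makes the sequence irreversible. The closest known reactions are the fluoride-triggered opening of 2-(4-siloxyaryl)cyclopropane-1,1-diesters to p-quinone methides that are trapped by nucleophiles, the nitroaldol reaction of secondary nitroalkanes with formaldehyde, and the intramolecular oxa-1,6-addition to p-quinone methides by which furanoid lignans are closed in nature; their merger into a formal [3+2] annulation of formaldehyde with a nitrocyclopropane is new. The only ring closed is the oxolane, by 5-exo-trig attack of oxygen on the quinone methide carbon. C2 is created in this closure and is controlled by C3: with C3–H eclipsing the exocyclic C=C (minimal allylic 1,3-strain) the tethered oxygen reaches only the face that places the aryl group trans to the C3 hydroxymethyl group, which is also the thermodynamically preferred arrangement, so both C2 epimers of the cyclopropane converge, while C4 becomes a quaternary nitro-bearing centre whose configuration is erased in step 8. The step needs C-hydroxymethylation of the nitronate and 5-exo closure to win over re-closure to the cyclopropane, O-cyclisation of the nitronate and oligomerisation; this should be secured because those side products keep a leaving group para to the phenoxide and can revert, whereas the oxolane ends in a poor alkoxide leaving group, and by excess formaldehyde at high dilution.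

Step 8
Reactants: 14 the 4-nitrooxolane
Product: 15 5-methoxylariciresinol, (2S,3R,4R)-2-(4-hydroxy-3,5-dimethoxyphenyl)-4-[(4-hydroxy-3-methoxyphenyl)methyl]-3-(hydroxymethyl)oxolane
Conditions: Bu3SnH (5 equiv), AIBN (0.3 equiv), toluene, 100 °C
Reagents that add atoms: none
Why: radical denitration of a tertiary nitroalkane (stannyl radical adds to a nitro oxygen, the adduct fragments to tributyltin nitrite and the planar C4 radical): both C4 epimers give the same radical, and hydrogen should be delivered from Bu3SnH to the face anti to the adjacent C3 hydroxymethyl group, which places the benzyl group cis to it and sets C4 as R.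

Step 9
Reactants: 15 5-methoxylariciresinol, 16 ferulic acid
Product: 17 [(2S,3R,4R)-2-(4-hydroxy-3,5-dimethoxyphenyl)-4-[(4-hydroxy-3-methoxyphenyl)methyl]oxolan-3-yl]methyl (E)-3-(4-hydroxy-3-methoxyphenyl)prop-2-enoate
Conditions: PPh3, DIAD, THF, 0 °C to rt
Reagents that add atoms: none
Why: Mitsunobu esterification, in which the only aliphatic alcohol is activated as its alkoxyphosphonium ion and displaced by the carboxylate of 16, far more acidic than the three phenols, so that the phenols and the (E)-alkene should stay untouched; no stereocenter is affected.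

**Compound list**

1 | sinapaldehyde, (E)-3-(4-hydroxy-3,5-dimethoxyphenyl)prop-2-enal | COc1cc(/C=C/C=O)cc(OC)c1O | starting material
2 | (E)-3-[4-(tert-butyldimethylsilyloxy)-3,5-dimethoxyphenyl]prop-2-enal | COc1cc(/C=C/C=O)cc(OC)c1O[Si](C)(C)C(C)(C)C | intermediate
3 | (E)-2-methoxy-4-(2-nitroethenyl)phenol | COc1cc(/C=C/[N+](=O)[O-])ccc1O | starting material
4 | 2-methoxy-4-(2-nitroethyl)phenol | COc1cc(CC[N+](=O)[O-])ccc1O | intermediate
5 | tert-butyl[2-methoxy-4-(2-nitroethyl)phenoxy]dimethylsilane | COc1cc(CC[N+](=O)[O-])ccc1O[Si](C)(C)C(C)(C)C | intermediate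
6 | potassium nitronate of 5 | COc1cc(CC=[N+]([O-])[O-])ccc1O[Si](C)(C)C(C)(C)C.[K+] | intermediate (not isolated)
7 | [4-(2-bromo-2-nitroethyl)-2-methoxyphenoxy](tert-butyl)dimethylsilane, racemic | COc1cc(CC(Br)[N+](=O)[O-])ccc1O[Si](C)(C)C(C)(C)C | intermediate
8 | (1R,3S)-2-[[4-(tert-butyldimethylsilyloxy)-3-methoxyphenyl]methyl]-3-[4-(tert-butyldimethylsilyloxy)-3,5-dimethoxyphenyl]-2-nitrocyclopropane-1-carbaldehyde, formyl trans to aryl, C2 epimers | O=C[C@H]1C([N+](=O)[O-])(Cc2ccc(O[Si](C)(C)C(C)(C)C)c(OC)c2)[C@@H]1c1cc(OC)c(O[Si](C)(C)C(C)(C)C)c(OC)c1 | intermediate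
9 | [(1R,3S)-2-[[4-(tert-butyldimethylsilyloxy)-3-methoxyphenyl]methyl]-3-[4-(tert-butyldimethylsilyloxy)-3,5-dimethoxyphenyl]-2-nitrocyclopropyl]methanol, C2 epimers | OC[C@H]1C([N+](=O)[O-])(Cc2ccc(O[Si](C)(C)C(C)(C)C)c(OC)c2)[C@@H]1c1cc(OC)c(O[Si](C)(C)C(C)(C)C)c(OC)c1 | intermediate
10 | formaldehyde (used as paraformaldehyde) | C=O | starting material
11 | [(1R,3S)-3-(4-hydroxy-3,5-dimethoxyphenyl)-2-[(4-hydroxy-3-methoxyphenyl)methyl]-2-nitrocyclopropyl]methanol, reacting as its phenoxide | OC[C@H]1C([N+](=O)[O-])(Cc2ccc(O)c(OC)c2)[C@@H]1c1cc(OC)c(O)c(OC)c1 | intermediate (not isolated)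
12 | 4-[(2R)-2-(hydroxymethyl)-4-(4-hydroxy-3-methoxyphenyl)-3-nitrobutylidene]-2,6-dimethoxycyclohexa-2,5-dien-1-one, shown as the nitro tautomer and reacting as the nitronate | O=C1C(OC)=CC(=C[C@@H](CO)C([N+](=O)[O-])Cc2ccc(O)c(OC)c2)C=C1OC | intermediate (not isolated)
13 | 4-[(2R)-2,3-bis(hydroxymethyl)-4-(4-hydroxy-3-methoxyphenyl)-3-nitrobutylidene]-2,6-dimethoxycyclohexa-2,5-dien-1-one, C3 epimers | O=C1C(OC)=CC(=C[C@@H](CO)C(CO)([N+](=O)[O-])Cc2ccc(O)c(OC)c2)C=C1OC | intermediate (not isolated)
14 | [(2S,3R)-2-(4-hydroxy-3,5-dimethoxyphenyl)-4-[(4-hydroxy-3-methoxyphenyl)methyl]-4-nitrooxolan-3-yl]methanol, aryl trans to CH2OH, C4 epimers | OC[C@H]1C([N+](=O)[O-])(Cc2ccc(O)c(OC)c2)CO[C@@H]1c1cc(OC)c(O)c(OC)c1 | intermediate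
15 | 5-methoxylariciresinol, [(2S,3R,4R)-2-(4-hydroxy-3,5-dimethoxyphenyl)-4-[(4-hydroxy-3-methoxyphenyl)methyl]oxolan-3-yl]methanol | OC[C@H]1[C@@H](Cc2ccc(O)c(OC)c2)CO[C@@H]1c1cc(OC)c(O)c(OC)c1 | intermediate
16 | ferulic acid, (E)-3-(4-hydroxy-3-methoxyphenyl)prop-2-enoic acid | COc1cc(/C=C/C(=O)O)ccc1O | starting material
17 | [(2S,3R,4R)-2-(4-hydroxy-3,5-dimethoxyphenyl)-4-[(4-hydroxy-3-methoxyphenyl)methyl]oxolan-3-yl]methyl (E)-3-(4-hydroxy-3-methoxyphenyl)prop-2-enoate | COc1cc(/C=C/C(=O)OC[C@H]2[C@@H](Cc3ccc(O)c(OC)c3)CO[C@@H]2c2cc(OC)c(O)c(OC)c2)ccc1O | target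

**Step count and risks**

Total step count: 9. Longest linear sequence: 8 steps (from 3 through steps 2 to 9).

Steps most likely to fail:

Step 7 (proposed new method). The quinone methide nitronate may be consumed by attack of its own nitronate oxygen or of a second molecule (O-cyclisation, oligomerisation), or the quinone methide may tautomerise under base to a styrene with loss of the C3 stereocentre, before hydroxymethylation and ring closure occur. The fallback uses known reaction types, separates the two bond formations and closes the ring under acid; it sets out from 9 and comes back at 14. Desilylation of 9 with K2CO3 in methanol lets the phenoxide-triggered opening run in a nucleophilic solvent, so that the quinone methide is captured at once by 1,6-addition of methanol to give the open-chain benzylic methyl ether F1. A separate Henry reaction of F1 with aqueous formaldehyde and Et3N gives the nitro diol F2. Camphorsulfonic acid in CH2Cl2 then ionises the p-hydroxybenzylic methyl ether of F2 and the C5 hydroxyl closes the oxolane (5-exo, thermodynamic 2,3-trans) to give 14.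

Step 5. Ring closure at the fully substituted bromonitro carbon may be slow, so that debromination or retro-Michael reaction erodes conversion and enantiopurity. The fallback reverses the polarity of the ring closure; it sets out from 2 and 5 (bypassing 7) and comes back at 8. Conjugate addition of nitroalkane 5 to enal 2 with the same (S)-prolinol silyl ether (iminium catalysis, benzoic acid, MeOH) gives the γ-nitro aldehyde F3 with the aryl-bearing carbon set. N-Iodosuccinimide with the same amine iodinates the aldehyde α-carbon through the enamine to give the α-iodo aldehyde F4 (not isolated). Et3N then closes the ring by C-alkylation of the nitronate at this secondary carbon (3-exo-tet, formyl trans to aryl) to give 8.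

Step 8. Facial selectivity in hydrogen-atom transfer to the C4 radical may be poor, or the phenolic O–H groups may retard the radical chain. The fallback changes the substrate so that a bulky group on C3 shields one face and no O–H donor is present; it sets out from 14 and comes back at 15. Silylation of all three hydroxyl groups (TBSCl, imidazole, DMF) gives the tris(silyl ether) F5. Denitration with (Me3Si)3SiH and AIBN, a bulkier hydrogen donor, gives the protected lariciresinol F6. TBAF buffered with AcOH then returns 15.

Further compounds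
F1 | step 7 | 4-[(2R)-2-(hydroxymethyl)-4-(4-hydroxy-3-methoxyphenyl)-1-methoxy-3-nitrobutyl]-2,6-dimethoxyphenol, epimers at C1 and C3 of the chain | COC([C@@H](CO)C([N+](=O)[O-])Cc1ccc(O)c(OC)c1)c1cc(OC)c(O)c(OC)c1
F2 | step 7 | 4-[(2R)-2,3-bis(hydroxymethyl)-4-(4-hydroxy-3-methoxyphenyl)-1-methoxy-3-nitrobutyl]-2,6-dimethoxyphenol, epimers at C1 and C3 of the chain | COC([C@@H](CO)C(CO)([N+](=O)[O-])Cc1ccc(O)c(OC)c1)c1cc(OC)c(O)c(OC)c1
F3 | step 5 | (3S)-3-[4-(tert-butyldimethylsilyloxy)-3,5-dimethoxyphenyl]-5-[4-(tert-butyldimethylsilyloxy)-3-methoxyphenyl]-4-nitropentanal, C4 epimers | O=CC[C@H](C([N+](=O)[O-])Cc1ccc(O[Si](C)(C)C(C)(C)C)c(OC)c1)c1cc(OC)c(O[Si](C)(C)C(C)(C)C)c(OC)c1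
F4 | step 5 | 2-iodo derivative of F3 (α-iodo aldehyde, epimers at C2 and C4, not isolated) | O=CC(I)[C@H](C([N+](=O)[O-])Cc1ccc(O[Si](C)(C)C(C)(C)C)c(OC)c1)c1cc(OC)c(O[Si](C)(C)C(C)(C)C)c(OC)c1
F5 | step 8 | tris(tert-butyldimethylsilyl) ether of 14 (both phenols and the primary alcohol silylated, C4 epimers) | CC(C)(C)[Si](C)(C)OC[C@H]1C([N+](=O)[O-])(Cc2ccc(O[Si](C)(C)C(C)(C)C)c(OC)c2)CO[C@@H]1c1cc(OC)c(O[Si](C)(C)C(C)(C)C)c(OC)c1
F6 | step 8 | tris(tert-butyldimethylsilyl) ether of 15, (2S,3R,4R) | CC(C)(C)[Si](C)(C)OC[C@H]1[C@@H](Cc2ccc(O[Si](C)(C)C(C)(C)C)c(OC)c2)CO[C@@H]1c1cc(OC)c(O[Si](C)(C)C(C)(C)C)c(OC)c1
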